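**Retrosynthetic overview**

1. The target triacid 29 is reached from pentacycle 25 by four functional-group steps: C4 methylation, C7 oxidation, C3 reduction, then cleavage of the C19 methyl ester and of a temporary C20–O12 lactone.
2. 25 comes from 24 by an intramolecular Diels–Alder reaction that forms C1–C2 and C5–C10 and closes rings A and B in one operation on a preformed C/D bicyclo[3.2.1]octane.
3. Enabling feature: in ring A the C3 oxygen and the C19 carboxyl on C4 map onto a 2-silyloxy-3-carbomethoxy diene C2=C3–C4=C5; the C20 carboxyl on C10 makes C1=C10 an acrylate; C5 and C10 are joined through C6–C8–C9 (ring B); the 12α-oxygen lies 1,3-diaxial to C10 on ring C, so C20 can be tied to O12 as a δ-lactone that locks the dienophile.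
4. 24 comes from a Knoevenagel condensation at C5, an alkynol cyclocarbonylation (lactone), a conjugate alkynylation at C9 of bicyclic enone 15, a gold-catalysed 5-exo-dig closure of ring D (C13–C16) and an Ireland–Claisen rearrangement (C6–C8 bond; C8 and C6 set) of an ester of (R)-3-propargylcyclohex-2-enol.
5. Ring order: C (from 1), then D, then the temporary lactone, then A and B together.

Key step: step 14

Remark: all intermediates carry gibberellane atom numbers (C1–C20; α is the face of C20), and acid 6 is taken as a catalogue compound (otherwise one oxidation step from 3-[(tert-butyldimethylsilyl)oxy]propan-1-ol).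

**Route**

Step 1
Reactants: 1 3-ethoxycyclohex-2-en-1-one; 2 propargyl bromide (3-bromoprop-1-yne)
Product: 4 3-(prop-2-yn-1-yl)cyclohex-2-en-1-one, via tertiary allylic alcohol 3 (not isolated)
Conditions: 2, Mg, HgCl2 (cat.), Et2O, 0 °C; add 1, −78 → 0 °C; then 1 M HCl, 0 °C
Reagents that add atoms: none
Why: Stork–Danheiser alkylative carbonyl transposition: the propargyl/allenyl Grignard reagent adds 1,2 to the vinylogous ester, and cold dilute acid hydrolyses the enol ether and eliminates water to the 3-substituted enone, with no stereocentre formed.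

Step 2
Reactants: 4 3-(prop-2-yn-1-yl)cyclohex-2-en-1-one
Product: 5 (R)-3-(prop-2-yn-1-yl)cyclohex-2-en-1-ol
Conditions: (S)-Me-CBS oxazaborolidine [(S)-1-methyl-3,3-diphenyltetrahydro-1H,3H-pyrrolo[1,2-c][1,3,2]oxazaborole] (10 mol%), catecholborane, toluene, −78 °C; MeOH, then aq. NaOH wash
Reagents that add atoms: none
Why: Corey–Bakshi–Shibata reduction, in which the oxazaborolidine–borane complex places the alkenyl flank as the large group and delivers hydride to one carbonyl face, should set the carbinol centre (future C11) as R, the alkyne being inert to catecholborane at this temperature.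

Step 3
Reactants: 5 (R)-3-(prop-2-yn-1-yl)cyclohex-2-en-1-ol; 6 3-[(tert-butyldimethylsilyl)oxy]propanoic acid
Product: 7 (R)-3-(prop-2-yn-1-yl)cyclohex-2-en-1-yl 3-[(tert-butyldimethylsilyl)oxy]propanoate
Conditions: DCC, DMAP (cat.), CH2Cl2, 0 °C → rt
Reagents that add atoms: none
Why: Steglich esterification acylates the secondary allylic alcohol under neutral conditions without touching its stereocentre.

Step 4
Reactants: 7 (R)-3-(prop-2-yn-1-yl)cyclohex-2-en-1-yl 3-[(tert-butyldimethylsilyl)oxy]propanoate
Product: 10 (2S)-3-[(tert-butyldimethylsilyl)oxy]-2-[(1R)-1-(prop-2-yn-1-yl)cyclohex-2-en-1-yl]propanoic acid, via silyl ketene acetal 8 (not isolated), via rearranged silyl ester 9 (not isolated)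
Conditions: Me3SiCl, Et3N, THF/DMPU (4:1), −78 °C; LiN(i-Pr)2 (2.3 equiv), −78 → 60 °C; then 1 M NaOH, MeOH, rt; 1 M HCl to pH 4
Reagents that add atoms: none
Why: Ireland–Claisen rearrangement: in-situ silylation traps the (Z)-ketene acetal before β-elimination, and the [3,3] shift through the boat-like transition state usual for cyclohex-2-enyl esters delivers C6 to the ring face that carried the ester oxygen, so the carbinol centre is relayed to quaternary C8 and the ketene acetal geometry sets C6, while the transient C-silyl group on the alkyne and the silyl ester fall off in the basic work-up.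

Step 5
Reactants: 10 acid from step 4
Product: 11 3-[(tert-butyldimethylsilyl)oxy]-2-[1-(prop-2-yn-1-yl)cyclohex-2-en-1-yl]propan-1-ol (C6 and C8 as in 10)
Conditions: LiAlH4, THF, 0 °C → rt; aq. NaOH work-up
Reagents that add atoms: none
Why: Hydride reduction of the carboxylic acid to the primary alcohol (C5–OH) leaves the silyl ether, alkene and alkyne untouched and does not affect C6 or C8.

Step 6
Reactants: 11 primary alcohol from step 5
Product: 12 triethylsilyl ether of 11
Conditions: Et3SiCl, imidazole, CH2Cl2, 0 °C
Reagents that add atoms: chlorotriethylsilane (TESCl), CC[Si](CC)(CC)Cl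
Why: Standard silylation gives a C5–O triethylsilyl ether that can later be told apart from the C7–O tert-butyldimethylsilyl ether.

Step 7
Reactants: 12 triethylsilyl ether from step 6
Product: 13 4,4-disubstituted cyclohex-2-en-1-one (C12 ketone with C9=C11)
Conditions: CrO3, 3,5-dimethylpyrazole, CH2Cl2, −20 °C
Reagents that add atoms: chromium trioxide, O=[Cr](=O)=O
Why: Allylic oxidation with the CrO3–3,5-dimethylpyrazole complex should oxidise the only ring allylic methylene (C12) to the enone, the other allylic carbon being quaternary C8, without touching stereocentres.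

Step 8
Reactants: 13 enone from step 7
Product: 15 7-methylidenebicyclo[3.2.1]oct-3-en-2-one carrying the C6 side chain at the bridgehead (C12 ketone with C9=C11 and C16=C17), via silyl dienol ether 14 (not isolated)
Conditions: TBSOTf, Et3N, CH2Cl2, 0 °C; filter through basic Al2O3, concentrate; Ph3PAuCl (5 mol%), AgBF4 (5 mol%), toluene/MeOH (10:1), rt
Reagents that add atoms: none
Why: Soft enolisation can occur only at C13 (C8 is quaternary) and gives the cross-conjugated silyl dienol ether, whose C13 adds 5-exo-dig to the alkyne activated by monovalent gold (Conia-ene-type carbocyclisation of a silyl enol ether), closing ring D with the exocyclic methylene and fixing C13 through the bridge from C8.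

Step 9
Reactants: 15 bicyclic enone from step 8; 16 (trimethylsilyl)acetylene
Product: 18 9α-ethynyl ketone (H9 β), via bis-silylated adduct 17 (not isolated)
Conditions: 16, n-BuLi, THF, −78 °C; ZnBr2, 0 °C; then 15, Me3SiOTf, Et2O/THF, −40 °C; then K2CO3, MeOH, rt
Reagents that add atoms: none
Why: Silyl-triflate-promoted conjugate addition of an alkynylzinc reagent should occur at C9 on the face anti to the two-carbon C15–C16 bridge (the exo face beside the one-carbon C14 bridge), placing C10 α and H9 β, and methanolic K2CO3 then removes both trimethylsilyl groups.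

Step 10
Reactants: 18 9α-ethynyl ketone from step 9
Product: 19 12α-alcohol (hydroxyl and ethynyl group 1,3-cis-diaxial on ring C)
Conditions: LiBH(s-Bu)3, THF, −78 °C; H2O
Reagents that add atoms: none
Why: The bulky hydride should attack the C12 ketone along the equatorial trajectory, away from the syn-axial C9 ethynyl group and the C14 bridge, to give the axial 12α-alcohol (substrate-controlled ketone reduction).

Step 11
Reactants: 19 12α-alcohol from step 10
Product: 20 α-methylene δ-lactone (C20 carbonyl bonded to O12 with C10=C1 exocyclic)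
Conditions: PdI2 (5 mol%), n-Bu3P (10 mol%), CO (7 bar), MeCN, 75 °C
Reagents that add atoms: carbon monoxide, [C-]#[O+]
Why: Palladium-catalysed cyclocarbonylation of an alkynol (alkoxycarbonyl–palladium formation, syn addition across the alkyne, protonolysis) gives the α-methylene δ-lactone, which can close only because O12 and C10 are 1,3-diaxial, with no stereocentre changed.

Step 12
Reactants: 20 α-methylene δ-lactone from step 11
Product: 21 aldehyde (C5 formyl group with C7–O silyl ether retained)
Conditions: (COCl)2, DMSO, CH2Cl2, −78 → −35 °C; Et3N, −78 → 0 °C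
Reagents that add atoms: none
Why: Swern conditions cleave and oxidise a primary triethylsilyl ether directly to the aldehyde while the tert-butyldimethylsilyl ether, the lactone and the alkenes are untouched, and the low temperature should preserve the C6 stereocentre.

Step 13
Reactants: 21 aldehyde from step 12; 22 methyl acetoacetate
Product: 23 (Z)-alkylidene acetoacetate (C5=C4 with C6 cis to the ester)
Conditions: TiCl4, pyridine, THF, 0 °C → rt
Reagents that add atoms: none
Why: Knoevenagel condensation under TiCl4/pyridine tolerates the hindered α-branched aldehyde and should give mainly the Z isomer, with the bulky C6 residue cis to the ester and trans to the acetyl group, as the diene geometry requires.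

Step 14
Reactants: 23 (Z)-alkylidene acetoacetate from step 13
Product: 25 pentacyclic Diels–Alder adduct (C3 silyl enol ether with rings A and B closed), via silyloxy diene 24 (not isolated)
Conditions: TBSOTf, Et3N, CH2Cl2, 0 °C; filter through basic Al2O3, exchange solvent to toluene (trace Et3N, BHT); 110 °C, sealed tube
Reagents that add atoms: tert-butyldimethylsilyl trifluoromethanesulfonate (TBSOTf), CC(C)(C)[Si](C)(C)OS(=O)(=O)C(F)(F)F
Why: Soft enolisation of the acetyl methyl group (C6–H is shielded by quaternary C8) gives the 2-silyloxy-3-carbomethoxy diene C2=C3–C4=C5, which on heating adds across the tethered α-methylene lactone C1=C10 in a concerted, asynchronous normal-demand [4+2] in which the electron-rich C2 terminus bonds first to the β-carbon C1. The closest known reaction type is the type 1 intramolecular Diels–Alder reaction of a 1,3,8-nonatriene bearing a 2-silyloxy diene, which gives a hydrindane. Ring A (six-membered) is closed by the cycloaddition itself and ring B (five-membered) by the internal bond C5–C10 over the three-atom tether C6–C8–C9, so the regiochemistry is fixed by the tether and agrees with the electronic preference. C10 is controlled by C9 and the temporary lactone, which holds C20 syn to C11 and leaves only the alkene face turned towards C8 open, so C20 ends α. C5 is controlled by C6 and the endo rule: 1,3-allylic strain with the cis ester on C4 keeps H6 in the diene plane and C8 on one diene face, and that face is the one used in the transition state with the lactone carbonyl endo, which gives the trans A/B fusion (H5 β, trans to H6). The step needs endo over exo selectivity and an s-cis diene of the correct C4=C5 geometry; the exo (cis-fused) path would have to turn the C7 silyloxymethyl group instead of H6 against the C4 ester, and the Z geometry from step 13 secures the diene.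

Step 15
Reactants: 25 Diels–Alder adduct from step 14
Product: 26 3-ketone with 4β-methyl (C18) and 4α-methoxycarbonyl (C19)
Conditions: Bu4N[Ph3SiF2], MeI, THF, 0 °C → rt
Reagents that add atoms: iodomethane, CI
Why: Fluoride-mediated enolate alkylation: the tetrabutylammonium enolate of the β-keto ester is C-methylated on the β face, opposite the 1,3-diaxial C20 lactone carbonyl on C10, so that C18 becomes equatorial and C19 axial and cis to C20, while the alkyl silyl ether survives this fluoride source.

Step 16
Reactants: 26 methylated keto ester from step 15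
Product: 27 7-oic acid
Conditions: CrO3, H2SO4, H2O, acetone, 0 °C → rt
Reagents that add atoms: water, O
Why: Jones oxidation cleaves the primary silyl ether under its acidic conditions and oxidises the C7 alcohol through the aldehyde to the acid, the ketone, esters, lactone and exocyclic alkene tolerating the reagent and C6 already being in the more stable arrangement trans to C4.

Step 17
Reactants: 27 keto acid from step 16
Product: 28 3β-alcohol
Conditions: LiBH(s-Bu)3 (2.5 equiv), THF, −78 °C; 1 M HCl
Reagents that add atoms: none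
Why: The bulky borohydride reduces the hindered C3 ketone by equatorial attack to the axial 3β-alcohol (substrate-controlled reduction), the lactone and ester being inert at this temperature and one equivalent being consumed by the acid.

Step 18
Reactants: 28 3β-alcohol from step 17
Product: 29 the target gibberellin (3β,12α-dihydroxy 7,19,20-triacid)
Conditions: NaSEt, DMF, 90 °C; then 2 M NaOH, rt; 1 M HCl to pH 3, 0 °C
Reagents that add atoms: sodium hydroxide, [Na+].[OH-]
Why: Thiolate cleaves the hindered C19 methyl ester by SN2 attack at the methyl carbon without forming a C3 alkoxide (no retro-aldol), hydroxide then opens the δ-lactone by acyl–oxygen cleavage with retention at C12, and cold acidification should give the triacid.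

**Compound list**

1 | 3-ethoxycyclohex-2-en-1-one | CCOC1=CC(=O)CCC1 | starting material
2 | propargyl bromide (3-bromoprop-1-yne) | C#CCBr | starting material
3 | 3-ethoxy-1-(prop-2-yn-1-yl)cyclohex-2-en-1-ol (racemic 1,2-adduct) | CCOC1=CC(O)(CC#C)CCC1 | intermediate
4 | 3-(prop-2-yn-1-yl)cyclohex-2-en-1-one | O=C1C=C(CC#C)CCC1 | intermediate
5 | (R)-3-(prop-2-yn-1-yl)cyclohex-2-en-1-ol (carbinol carbon is the future C11) | O[C@H]1C=C(CC#C)CCC1 | intermediate
6 | 3-[(tert-butyldimethylsilyl)oxy]propanoic acid | CC(C)(C)[Si](C)(C)OCCC(=O)O | starting material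
7 | (R)-3-(prop-2-yn-1-yl)cyclohex-2-en-1-yl 3-[(tert-butyldimethylsilyl)oxy]propanoate | CC(C)(C)[Si](C)(C)OCCC(=O)O[C@H]1C=C(CC#C)CCC1 | intermediate
8 | (Z)-trimethylsilyl ketene acetal of 7 with C-trimethylsilylated alkyne | C[Si](C)(C)O/C(=C\CO[Si](C)(C)C(C)(C)C)O[C@H]1C=C(CC#C[Si](C)(C)C)CCC1 | intermediate
9 | trimethylsilyl ester of 10 carrying the C-trimethylsilyl alkyne | C[Si](C)(C)C#CC[C@]1(C=CCCC1)[C@@H](CO[Si](C)(C)C(C)(C)C)C(=O)O[Si](C)(C)C | intermediate
10 | (2S)-3-[(tert-butyldimethylsilyl)oxy]-2-[(1R)-1-(prop-2-yn-1-yl)cyclohex-2-en-1-yl]propanoic acid (C6 and C8 set; acid carbon is C5) | C#CC[C@]1(C=CCCC1)[C@@H](CO[Si](C)(C)C(C)(C)C)C(=O)O | intermediate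
11 | 3-[(tert-butyldimethylsilyl)oxy]-2-[1-(prop-2-yn-1-yl)cyclohex-2-en-1-yl]propan-1-ol (C6, C8 as in 10) | C#CC[C@]1(C=CCCC1)[C@@H](CO[Si](C)(C)C(C)(C)C)CO | intermediate
12 | triethylsilyl ether of 11 (C5–OTES, C7–OTBS) | C#CC[C@]1(C=CCCC1)[C@@H](CO[Si](C)(C)C(C)(C)C)CO[Si](CC)(CC)CC | intermediate
13 | 4-(prop-2-yn-1-yl)-4-{1-[(tert-butyldimethylsilyl)oxy]-3-[(triethylsilyl)oxy]propan-2-yl}cyclohex-2-en-1-one (C12 ketone, C9=C11) | C#CC[C@]1(C=CC(=O)CC1)[C@@H](CO[Si](C)(C)C(C)(C)C)CO[Si](CC)(CC)CC | intermediate
14 | cross-conjugated tert-butyldimethylsilyl dienol ether of 13 (C12–OSi, C12=C13, C9=C11) | C#CC[C@]1(C=CC(O[Si](C)(C)C(C)(C)C)=CC1)[C@@H](CO[Si](C)(C)C(C)(C)C)CO[Si](CC)(CC)CC | intermediate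
15 | 7-methylidenebicyclo[3.2.1]oct-3-en-2-one with the C6 side chain at bridgehead C8 (rings C and D; C12 ketone, C9=C11, C16=C17) | C=C1C[C@@]2(C[C@H]1C(=O)C=C2)[C@@H](CO[Si](C)(C)C(C)(C)C)CO[Si](CC)(CC)CC | intermediate
16 | (trimethylsilyl)acetylene | C#C[Si](C)(C)C | starting material
17 | C12 trimethylsilyl enol ether (C11=C12) with 9α-[(trimethylsilyl)ethynyl] group | C=C1C[C@@]2(C[C@H]1C(O[Si](C)(C)C)=C[C@H]2C#C[Si](C)(C)C)[C@@H](CO[Si](C)(C)C(C)(C)C)CO[Si](CC)(CC)CC | intermediate
18 | 9α-ethynyl-12-ketone (H9 β) | C=C1C[C@@]2(C[C@H]1C(=O)C[C@H]2C#C)[C@@H](CO[Si](C)(C)C(C)(C)C)CO[Si](CC)(CC)CC | intermediate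
19 | 9α-ethynyl-12α-alcohol | C=C1C[C@@]2(C[C@H]1[C@@H](O)C[C@H]2C#C)[C@@H](CO[Si](C)(C)C(C)(C)C)CO[Si](CC)(CC)CC | intermediate
20 | α-methylene δ-lactone (C20(=O)–O12, C10=C1), C5–OTES, C7–OTBS | C=C1C[C@@]2(C[C@H]1[C@@H]3C[C@H]2C(=C)C(=O)O3)[C@@H](CO[Si](C)(C)C(C)(C)C)CO[Si](CC)(CC)CC | intermediate
21 | lactone aldehyde (C5 = CHO) | C=C1C[C@@]2(C[C@H]1[C@@H]3C[C@H]2C(=C)C(=O)O3)[C@@H](CO[Si](C)(C)C(C)(C)C)C=O | intermediate
22 | methyl acetoacetate | COC(=O)CC(C)=O | starting material
23 | (Z)-alkylidene acetoacetate (C5=C4; C6 cis to CO2Me) | C=C1C[C@@]2(C[C@H]1[C@@H]3C[C@H]2C(=C)C(=O)O3)[C@@H](CO[Si](C)(C)C(C)(C)C)/C=C(\C(=O)OC)C(C)=O | intermediate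
24 | 2-silyloxy-3-carbomethoxy diene (C2=C3(OTBS)–C4(CO2Me)=C5) tethered to the methylene lactone | C=C1C[C@@]2(C[C@H]1[C@@H]3C[C@H]2C(=C)C(=O)O3)[C@@H](CO[Si](C)(C)C(C)(C)C)/C=C(\C(=O)OC)C(=C)O[Si](C)(C)C(C)(C)C | intermediate
25 | pentacyclic Diels–Alder adduct: C3(OTBS)=C4(CO2Me), trans A/B, 20,12α-lactone, C7–OTBS | C=C1C[C@]23C[C@H]1[C@@H]4C[C@H]2[C@]5(C(=O)O4)CCC(O[Si](C)(C)C(C)(C)C)=C(C(=O)OC)[C@H]5[C@@H]3CO[Si](C)(C)C(C)(C)C | intermediate
26 | 3-oxo-4β-methyl-4α-methoxycarbonyl lactone, C7–OTBS | C=C1C[C@]23C[C@H]1[C@@H]4C[C@H]2[C@]5(C(=O)O4)CCC(=O)[C@@](C)(C(=O)OC)[C@H]5[C@@H]3CO[Si](C)(C)C(C)(C)C | intermediate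
27 | 3-oxo 7-oic acid (19-methyl ester, 20,12α-lactone) | C=C1C[C@]23C[C@H]1[C@@H]4C[C@H]2[C@]5(C(=O)O4)CCC(=O)[C@@](C)(C(=O)OC)[C@H]5[C@@H]3C(=O)O | intermediate
28 | 3β-hydroxy 7-oic acid (19-methyl ester, 20,12α-lactone) | C=C1C[C@]23C[C@H]1[C@@H]4C[C@H]2[C@]5(C(=O)O4)CC[C@H](O)[C@@](C)(C(=O)OC)[C@H]5[C@@H]3C(=O)O | intermediate
29 | target gibberellin: 3β,12α-dihydroxy C20-gibberellin 7,19,20-triacid with the C16=C17 exocyclic methylene (the compound named in the task) | C=C1C[C@]23C[C@H]1[C@@H](O)C[C@H]2[C@]1(C(=O)O)CC[C@H](O)[C@@](C)(C(=O)O)[C@H]1[C@@H]3C(=O)O | target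

**Step count and risks**

Total step count: 18. Longest linear sequence: 18 steps (1 to 29); 6, 16 and 22 enter as purchased reagents.

Steps most likely to fail:

1. Step 14. The silyl dienol ether may decompose on heating, or the cycloaddition may run with poor endo/exo selectivity and give the cis A/B fusion. The fallback is the anionic, stepwise variant and sets out from 23: LiN(SiMe3)2 in THF at −78 → 0 °C deprotonates the acetyl methyl group, the cross-conjugated lithium dienolate adds through C2 to C1 of the methylene lactone, and the lactone enolate then closes onto C5 (intramolecular double Michael addition). Aqueous NH4Cl gives the 3-oxo-4-methoxycarbonyl β-keto ester F1. C-methylation of it with K2CO3 and MeI in acetone gives 26, where the route is rejoined.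

2. Step 4. The ester enolate may lose silanolate by β-elimination before it is silylated, or the rearrangement may leak through the chair transition state and erode control at C6. The fallback sets out from 5 and separates the two stereocentres. Johnson–Claisen rearrangement (CH3C(OEt)3, cat. EtCO2H, 140 °C) gives ethyl 2-[1-(prop-2-yn-1-yl)cyclohex-2-en-1-yl]acetate F2 with C8 set by chirality transfer. Reduction with i-Bu2AlH in CH2Cl2 at −78 °C gives the aldehyde F3. Enamine-catalysed α-hydroxymethylation (aqueous formaldehyde, the matching enantiomer of α,α-diphenylprolinol trimethylsilyl ether, toluene/pH 7 buffer) gives the β-hydroxy aldehyde F4 with C6 set by the catalyst. TBSCl and imidazole give the silyl ether aldehyde F5, and NaBH4 in MeOH at 0 °C gives 11, where the route is rejoined.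

3. Step 11. The hindered axial alkyne may fail to insert, or O12 may add directly to the activated alkyne (cycloisomerisation) instead of being carbonylated. The fallback sets out from 19: Markovnikov haloboration–protonolysis (B-iodo-9-borabicyclo[3.3.1]nonane, hexane, −20 °C; AcOH) gives the 2-iodoalkene F6. Carbonylative lactonisation by oxidative addition of zerovalent palladium (Pd(PPh3)4, CO 1 bar, Et3N, MeCN, 60 °C) then gives 20, where the route is rejoined.

Further compounds
F1 | step 14 | 3-oxo-4-methoxycarbonyl β-keto ester (C4–H, keto/enol; trans A/B; 20,12α-lactone; C7–OTBS) | C=C1C[C@]23C[C@H]1[C@@H]4C[C@H]2[C@]5(C(=O)O4)CCC(=O)C(C(=O)OC)[C@H]5[C@@H]3CO[Si](C)(C)C(C)(C)C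
F2 | step 4 | ethyl 2-[1-(prop-2-yn-1-yl)cyclohex-2-en-1-yl]acetate (C8 as in 10) | C#CC[C@]1(C=CCCC1)CC(=O)OCC
F3 | step 4 | 2-[1-(prop-2-yn-1-yl)cyclohex-2-en-1-yl]acetaldehyde (C8 as in 10) | C#CC[C@]1(C=CCCC1)CC=O
F4 | step 4 | 3-hydroxy-2-[1-(prop-2-yn-1-yl)cyclohex-2-en-1-yl]propanal (C6, C8 as in 10) | C#CC[C@]1(C=CCCC1)[C@@H](CO)C=O
F5 | step 4 | 3-[(tert-butyldimethylsilyl)oxy]-2-[1-(prop-2-yn-1-yl)cyclohex-2-en-1-yl]propanal (C6, C8 as in 10) | C#CC[C@]1(C=CCCC1)[C@@H](CO[Si](C)(C)C(C)(C)C)C=O
F6 | step 11 | 9α-(1-iodoethenyl)-12α-alcohol | C=C1C[C@@]2(C[C@H]1[C@@H](O)C[C@H]2C(I)=C)[C@@H](CO[Si](C)(C)C(C)(C)C)CO[Si](CC)(CC)CC
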